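## The problem

The target 23 is a flavone: a chromen-4-one (ring A fused to the pyranone ring C) that carries ring B at C2. It has no stereocentre, and each prenyl (3-methylbut-2-enyl) double bond ends in two methyl groups, so nothing has to be controlled in space. The difficulty lies in the substitution pattern and in functional-group tolerance. Ring A is fully substituted (5-OH, 6-prenyl, 7-OMe, 8-prenyl), C3 bears the third prenyl group, and the C2–C1' bond is crowded by that prenyl group on one side and the C2' hydroxyl on the other. Ring B is a 2',4',5'-trihydroxyphenyl (hydroxyquinol) unit, which autoxidises easily and must be set free last, with air excluded. The trisubstituted alkenes lie next to phenols (6-prenyl/5-OH, 3-prenyl/2'-OH) and close to chromans or add HX under strong Brønsted or Lewis acids. They also rule out hydrogenolysis and boron trihalides, so protecting groups must leave under mild acid or by redox chemistry while the 7-methyl ether stays. The pyranone is a vinylogous ester that alkoxides and hard nucleophiles can open. What invites a de novo construction of ring B is its oxygen pattern: C2'–O and C5'–O are para, C4'–O sits beside C5', and C3' and C6' carry hydrogen. That is the 4-alkoxyphenol formed when a terminal alkyne (C1', C6'), one CO (C2') and an alkoxy(1-oxyvinyl)carbene (C5', C4', C3') are joined on chromium.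

## Retrosynthesis

**Unmasking ring B (23 ⇐ 22 ⇐ 21 ⇐ 20).** No skeletal bond is cut here, only the two O–C bonds that mask C4'–OH (a methoxymethyl acetal) and C5'–OH (a methyl ether). Towards a Lewis acid the C5' methyl ether would be indistinguishable from the one at C7. In 20, however, it stands para to the free C2' hydroxyl, so a two-electron oxidation expels it as methanol and gives quinone 21. Reduction to hydroquinone 22 and mild acid then give 23. These steps must leave the prenyl groups and 7-OMe untouched and keep air away from 22 and 23.

**Ring B (20 ⇐ 11 + 18).** Ring B is taken apart completely at C1'–C2', C2'–C3' and C5'–C6'. This gives the terminal alkyne 11 (C1', C6'), a carbonyl ligand of 18 (C2') and the carbene carbon of 18 with its 1-(methoxymethoxy)vinyl group (C5', C4', C3'). The neighbouring cuts are less attractive. A C2–C1' cut would need a cross-coupling of a C2-functionalised pyranone with an ortho-oxygenated aryl partner across the C3 prenyl group. The classical O1–C2 cut would need a pre-oxidised, triply protected ring B acid and a cyclodehydration beside a 2'-oxygen. The benzannulation places all three oxygens in one operation and delivers them differentiated (free OH, methyl ether, acetal), as the end game requires. Precursor 11 is simpler by one ring, six carbons and all of the oxidation-sensitive functionality. The forward reaction must insert the alkyne with its substituted carbon next to the incoming CO, and must prefer CO insertion and electrocyclisation to any reaction with the prenyl alkenes.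

**The carbene complex (18 ⇐ 14 + 15; 14 ⇐ 13 ⇐ 12).** Complex 18 is cut at the carbene carbon–vinyl bond and at O–CH3. This is the Fischer synthesis from Cr(CO)6 15 and the α-lithiated vinyl ether 16, through acylchromate 17 and O-methylation. The vinyl oxygen carries a methoxymethyl group because a purchasable alkyl vinyl ether would leave a C4' alkyl ether that cannot be removed beside 7-OMe. Vinyl ether 14 comes from bromide 13 by elimination, and 13 from 2-bromoethanol 12.

**The alkyne (11 ⇐ 10 ⇐ 9 ⇐ 8).** Removing the terminal alkyne carbon (the future C6') from 11 leaves aldehyde 10. This one-carbon homologation is preferred to coupling an acetylene with a C2-halogenated pyranone, for which the hydroxyketone chemistry used here offers no precursor. Aldehyde 10 is the oxidation product of alcohol 9, and 9 the reduction product of ester 8. Passing through the alcohol avoids a partial ester reduction that would have to stop at the aldehyde beside the C4 carbonyl.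

**Ring C (8 ⇐ 5 + 6).** Ring C is opened at O1–C2 and C2–C3, which gives ketone 5 and diethyl oxalate 6, by way of diketo ester 7. Because the C3 prenyl group is already on the side chain of 5, no late alkylation at C3 of a pyranone is needed. Because 5 is symmetric, either phenol can close ring C and the other becomes the chelated 5-OH. That hydroxyl is left unprotected from here on: as its phenoxide it shields the pyranone in the basic steps, and a protection of a hindered, hydrogen-bonded hydroxyl is saved.

**The acylphloroglucinol (5 ⇐ 4 + 2; 4 ⇐ 3; 3 ⇐ 1 + 2).** Ketone 5 is cut at the Cα–CH2 bond into acetophenone 4 and prenyl bromide 2; the alkylation is run on the polyanion, so no phenol protection is needed. Removing the O-methyl group of 4 gives triol 3, and cutting the two aryl–prenyl bonds gives 2,4,6-trihydroxyacetophenone 1 and again 2. Prenylation precedes methylation because C-alkylation works best on the fully ionised phloroglucinol. Methylation then only has to select the one hydroxyl para to the acetyl group.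

## Roads not taken

**Alternative 1:** ring A made last from a pyran-2-one, cut at C4a–C8a.
- **Forward step:** pyranone A1 is a 4-methoxy-3,5-diprenylpyran-2-one whose C6 side chain is a 2,4-dioxo-3-prenyl-4-[2,4,5-tris(methoxymethoxy)phenyl]butyl group. Mg(OMe)2 in methanol would open it to a methyl ester, and the side-chain methylene would condense onto that ester to give the acylphloroglucinol diketone A2.
- **Merits:** it follows polyketide logic, the methoxy group is fixed from the start, and ring B arrives fully oxygenated. In these respects it is better than steps 1 and 2 of the chosen route, which rely on a statistical C-prenylation and a selective O-methylation.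
- **Weak points:** A1 contains a 1,3-diketone whose methine is more acidic than the methylene that must react, and four electrophilic carbonyls, so other aldol and O-cyclisation modes compete. Placing prenyl groups at C3 and C5 of a pyranone and acylating its side chain is a long preparation. A2 is still one ring short, and its cyclodehydration to the tris(methoxymethyl) ether A5 has to choose between a ring A phenol and the masked 2'-oxygen.
- **Comparison:** A2 is the same diketone that ketone 5 would give by an aldol addition and an oxidation. The recyclisation therefore spends its effort on a ring that 1 supplies ready-made, and it is not shorter overall.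

**Alternative 2:** ring C formed in one step from two halves, cut at C3–C4 and O1–C2.
- **Forward step:** the symmetric aldehyde A3 and the aryl prenyl alkyne A4 would be joined under [Cp*RhCl2]2, AgSbF6 and Cu(OAc)2. Phenol-assisted activation of the aldehyde C–H bond by trivalent rhodium, alkyne insertion and C–O bond formation would give A5 directly.
- **Merits:** this is the most convergent plan. The whole skeleton, including the C3 prenyl group, appears in one step, the symmetry of A3 removes any choice of phenol, and only an acidic deprotection follows. It is clearly shorter than the chosen route, and that must be conceded.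
- **Weak points:** a cationic rhodium catalyst and a stoichiometric divalent copper oxidant at elevated temperature meet four trisubstituted alkenes next to free phenols, the setting for allylic C–H activation and oxidative chromene formation. A4 is a skipped enyne whose doubly activated CH2 isomerises easily to an allene or a conjugated enyne. The aldehyde is flanked by two hydroxyls and the alkyne by an ortho acetal, so the insertion is doubly hindered. AgSbF6 is a Lewis acid towards the three acetals.
- **Comparison:** the chosen plan offers a key step that needs no oxidant, acid or base and runs near 50 °C, where isolated alkenes and acetals are inert. It pays for this with five more steps.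

**Alternative 3:** ring C closed at O1–C8a by nucleophilic aromatic substitution.
- **Forward step:** the 2,6-difluoroaryl diketone A6 would be converted by K2CO3 in DMF into its enolate, whose distal oxygen displaces one fluoride to give the 5-fluoroflavone A7.
- **Merits:** the closure is robust and has a single oxygen nucleophile, so no ambiguity arises even with the 2'-oxygen present, and ring A needs no phenol protection. As a ring closure it is more secure than step 4 of the chosen route.
- **Weak points:** the 2,6-difluoro-4-methoxy-3,5-diprenylphenyl ketone has no cheap counterpart of 1 and would need repeated directed metalation and allylation of a fluoroanisole. The fluorine left at C5 of A7 must still be exchanged for hydroxyl to reach A5. That second substitution, on an electron-rich ring activated only by the peri carbonyl, uses hydroxide equivalents that also attack the pyranone.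
- **Comparison:** two further steps after the key step, added to the long preparation of A6, make this road longer than the chosen one, whose ring A chemistry starts from a symmetric, inexpensive phenol.

Key step: step 11

Assumption: the C5 hydroxyl, hydrogen-bonded to the C4 carbonyl, is carried unprotected from step 4 to the end, and 2,4,6-trihydroxyacetophenone is used dried from its commercial hydrate. Prenyl means 3-methylbut-2-enyl throughout.

## Route

Step 1
Reactants: 1 2,4,6-trihydroxyacetophenone; 2 prenyl bromide (1-bromo-3-methylbut-2-ene)
Product: 3 1-[2,4,6-trihydroxy-3,5-bis(3-methylbut-2-enyl)phenyl]ethanone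
Conditions: 2 (2.1 equiv), KOH (10% aq.), 0 °C → rt
Reagents that add atoms: none
Why: Aqueous-alkali C-prenylation of an acylphloroglucinol: in water the ambident polyphenoxide is alkylated on carbon by the soft allylic bromide, and each of the two free ring positions should take one prenyl group; mono- and geminally diprenylated by-products would be removed by chromatography.

Step 2
Reactants: 3 1-[2,4,6-trihydroxy-3,5-bis(3-methylbut-2-enyl)phenyl]ethanone
Product: 4 1-[2,6-dihydroxy-4-methoxy-3,5-bis(3-methylbut-2-enyl)phenyl]ethanone
Conditions: Me2SO4 (1.05 equiv), K2CO3 (1.1 equiv), acetone, rt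
Reagents that add atoms: dimethyl sulfate, COS(=O)(=O)OC
Why: Williamson O-methylation: the C4 hydroxyl, para to the acetyl group and not engaged in the hydrogen bond to the carbonyl, is the most acidic and is the one ionised by one equivalent of K2CO3, so one equivalent of the methylating agent should be taken up there alone.

Step 3
Reactants: 4 1-[2,6-dihydroxy-4-methoxy-3,5-bis(3-methylbut-2-enyl)phenyl]ethanone; 2 prenyl bromide
Product: 5 1-[2,6-dihydroxy-4-methoxy-3,5-bis(3-methylbut-2-enyl)phenyl]-5-methylhex-4-en-1-one
Conditions: LiN(iPr)2 (3.3 equiv), THF, −78 → −20 °C; 2 (1.0 equiv), −78 → 0 °C; AcOH quench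
Reagents that add atoms: none
Why: Polyanion (bis-phenoxide enolate) alkylation of an ortho-hydroxyaryl methyl ketone: the enolate carbon is by far the most nucleophilic site of the trianion, so the single equivalent of allylic bromide should be taken up at the methyl carbon, and limiting the bromide guards against a second alkylation.

Step 4
Reactants: 5 1-[2,6-dihydroxy-4-methoxy-3,5-bis(3-methylbut-2-enyl)phenyl]-5-methylhex-4-en-1-one; 6 diethyl oxalate
Product: 8 ethyl 5-hydroxy-7-methoxy-3,6,8-tris(3-methylbut-2-enyl)-4-oxochromene-2-carboxylate, via diketo ester 7 (not isolated)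
Conditions: LiN(SiMe3)2 (4 equiv), THF, −78 → 0 °C; 6 (1.5 equiv), −78 °C → rt; AcOH quench; then TsOH·H2O (0.2 equiv), EtOH, 50 °C
Reagents that add atoms: none
Why: Crossed Claisen condensation of the ketone polyanion with the non-enolisable oxalate, then acid-catalysed hemiketalisation of either of the two equivalent phenols onto the 2-oxo group and dehydration (the classical chromone-2-carboxylate synthesis); the symmetry of 5 removes any regiochemical question, and catalytic sulfonic acid in warm ethanol is no stronger than the conditions under which prenylated phenols survive acetal cleavage.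

Step 5
Reactants: 8 ethyl 5-hydroxy-7-methoxy-3,6,8-tris(3-methylbut-2-enyl)-4-oxochromene-2-carboxylate
Product: 9 5-hydroxy-2-(hydroxymethyl)-7-methoxy-3,6,8-tris(3-methylbut-2-enyl)chromen-4-one
Conditions: NaBH4 (3 equiv), MeOH/THF, 0 °C
Reagents that add atoms: none
Why: Chemoselective borohydride reduction: the 2-carboxylate is activated by the ring oxygen and the conjugated pyranone, whereas the C4 carbonyl is a vinylogous ester further deactivated as its 5-phenoxide, so only the ester should be reduced.

Step 6
Reactants: 9 5-hydroxy-2-(hydroxymethyl)-7-methoxy-3,6,8-tris(3-methylbut-2-enyl)chromen-4-one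
Product: 10 5-hydroxy-7-methoxy-3,6,8-tris(3-methylbut-2-enyl)-4-oxochromene-2-carbaldehyde
Conditions: MnO2 (activated, 15 equiv), CH2Cl2, rt
Reagents that add atoms: none
Why: MnO2 oxidation of an allylic-type primary alcohol (C3=C2–CH2OH) to the aldehyde; the prenyl groups and the chelated phenol are not touched by this reagent.

Step 7
Reactants: 10 5-hydroxy-7-methoxy-3,6,8-tris(3-methylbut-2-enyl)-4-oxochromene-2-carbaldehyde
Product: 11 2-ethynyl-5-hydroxy-7-methoxy-3,6,8-tris(3-methylbut-2-enyl)chromen-4-one
Conditions: dimethyl (1-diazo-2-oxopropyl)phosphonate (1.3 equiv), K2CO3 (3 equiv), MeOH/THF, 0 °C → rt, short reaction time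
Reagents that add atoms: dimethyl (1-diazo-2-oxopropyl)phosphonate, CC(=O)C(=[N+]=[N-])P(=O)(OC)OC
Why: Ohira–Bestmann (Seyferth–Gilbert) homologation: methanolysis of the reagent gives the diazomethylphosphonate anion, which adds to the aldehyde, eliminates dimethyl phosphate and loses N2 with a 1,2-hydrogen shift to the terminal alkyne; the 5-phenoxide present under these conditions lowers the electrophilicity of the pyranone towards methoxide.

Step 8
Reactants: 12 2-bromoethanol
Product: 13 1-bromo-2-(methoxymethoxy)ethane
Conditions: MeOCH2Cl, iPr2NEt, CH2Cl2, 0 °C → rt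
Reagents that add atoms: chloromethyl methyl ether, COCCl
Why: Standard acetal protection of a primary alcohol with chloromethyl methyl ether and a hindered amine base; 13 can also be bought.

Step 9
Reactants: 13 1-bromo-2-(methoxymethoxy)ethane
Product: 14 methoxymethyl vinyl ether [(methoxymethoxy)ethene]
Conditions: KOH (powdered), tetraglyme, 120 °C, product distilled out; redistilled from CaH2
Reagents that add atoms: none
Why: E2 dehydrobromination of a 2-alkoxyethyl bromide, the usual entry to vinyl ethers; the volatile product leaves the basic medium by distillation.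

Step 10
Reactants: 14 methoxymethyl vinyl ether; 15 Cr(CO)6
Product: 18 pentacarbonyl[methoxy(1-(methoxymethoxy)vinyl)carbene]chromium, via 1-(methoxymethoxy)vinyllithium 16 (not isolated), via lithium acylchromate 17 (not isolated)
Conditions: s-BuLi, THF, −78 °C; 15, THF, −78 → 0 °C; solvent exchange; Me3OBF4, CH2Cl2, 0 °C; stored cold under Ar
Reagents that add atoms: trimethyloxonium tetrafluoroborate, C[O+](C)C.F[B-](F)(F)F
Why: Fischer synthesis of an alkoxycarbene complex: acetal-assisted α-lithiation of the vinyl ether, addition of the vinyllithium to a carbonyl ligand of Cr(CO)6 to give the acylchromate, and O-methylation by the hard oxonium salt; α-oxygenated alkenylcarbene complexes of zerovalent chromium made this way from lithiated enol ethers are isolable.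

Step 11
Reactants: 11 2-ethynyl-5-hydroxy-7-methoxy-3,6,8-tris(3-methylbut-2-enyl)chromen-4-one; 18 pentacarbonyl[methoxy(1-(methoxymethoxy)vinyl)carbene]chromium
Product: 20 5-hydroxy-2-[2-hydroxy-5-methoxy-4-(methoxymethoxy)phenyl]-7-methoxy-3,6,8-tris(3-methylbut-2-enyl)chromen-4-one, via tricarbonylchromium arene complex 19 (not isolated)
Conditions: 18 (1.5 equiv), THF (degassed, 0.05 M), 50 °C, Ar; then air, daylight, Et2O/MeCN, rt
Reagents that add atoms: none
Why: Dötz benzannulation of an alkenyl(alkoxy)carbene complex of zerovalent chromium with a terminal alkyne, the closest known cases being carbene complexes from lithiated enol ethers reacting with aryl- and alkenylacetylenes. Loss of one CO from 18 frees a site for 11, which inserts into the Cr=C bond so that the alkyne CH (C6') bonds to the carbene carbon (C5') and chromium moves to C1'; CO insertion there gives a chromium-bound dienylketene (C1'–C2'). Ring B then closes by 6π-electrocyclisation of this ketene (C2'–C3', ketene carbon to the vinyl CH2), and the cyclohexadienone enolises to the phenol, first as the Cr(CO)3 complex 19, from which air and light release 20. No stereocentre is formed. The selectivity needed is the direction of alkyne insertion, and it is secured sterically: a terminal alkyne places its substituted carbon next to the incoming CO, so the chromonyl group ends up ortho to the new hydroxyl and the oxygens fall at C2', C4' and C5'. Preference for benzannulation over cyclopropanation or metathesis of the prenyl groups rests on the alkenyl carbene, on the donor solvent THF, which favours CO insertion, and on the low reactivity of unactivated trisubstituted alkenes towards these intermediates. The chelated 5-OH should not interfere, since the reaction itself produces a phenol and needs neither acid nor base.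

Step 12
Reactants: 20 5-hydroxy-2-[2-hydroxy-5-methoxy-4-(methoxymethoxy)phenyl]-7-methoxy-3,6,8-tris(3-methylbut-2-enyl)chromen-4-one
Product: 21 2-[5-hydroxy-7-methoxy-3,6,8-tris(3-methylbut-2-enyl)-4-oxochromen-2-yl]-5-(methoxymethoxy)cyclohexa-2,5-diene-1,4-dione
Conditions: (NH4)2Ce(NO3)6 (2.2 equiv), MeCN/H2O, 0 °C, 10 min
Reagents that add atoms: water, O
Why: Oxidative demethylation of a para-methoxyphenol by two equivalents of tetravalent cerium: two-electron oxidation gives an oxocarbenium ion, water adds at C5' and methanol is lost; ring A has no para-dioxygenated pair, so 7-OMe cannot be oxidised out, and isolated prenyl alkenes tolerate the brief cold treatment, as in prenylquinone syntheses.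

Step 13
Reactants: 21 2-[5-hydroxy-7-methoxy-3,6,8-tris(3-methylbut-2-enyl)-4-oxochromen-2-yl]-5-(methoxymethoxy)cyclohexa-2,5-diene-1,4-dione
Product: 23 5-hydroxy-7-methoxy-3,6,8-tris(3-methylbut-2-enyl)-2-(2,4,5-trihydroxyphenyl)chromen-4-one, via hydroquinone 22 (not isolated)
Conditions: Na2S2O4 (3 equiv), THF/H2O, rt, Ar; extraction under Ar; then HCl (2 M in MeOH, degassed), 40 °C
Reagents that add atoms: none
Why: Na2S2O4 reduces the quinone to the hydroquinone, and mild methanolic acid then cleaves the aryl methoxymethyl acetal by transacetalisation without touching the 7-methyl ether; degassed solvents keep the hydroxyquinol from reoxidising, and dilute acid at low temperature should not cyclise the prenyl groups onto the neighbouring phenols.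

## Compound list

1 | 2,4,6-trihydroxyacetophenone | CC(=O)c1c(O)cc(O)cc1O | starting material
2 | prenyl bromide (1-bromo-3-methylbut-2-ene) | CC(C)=CCBr | starting material
3 | 1-[2,4,6-trihydroxy-3,5-bis(3-methylbut-2-enyl)phenyl]ethanone | CC(=O)c1c(O)c(CC=C(C)C)c(O)c(CC=C(C)C)c1O | intermediate
4 | 1-[2,6-dihydroxy-4-methoxy-3,5-bis(3-methylbut-2-enyl)phenyl]ethanone | CC(=O)c1c(O)c(CC=C(C)C)c(OC)c(CC=C(C)C)c1O | intermediate
5 | 1-[2,6-dihydroxy-4-methoxy-3,5-bis(3-methylbut-2-enyl)phenyl]-5-methylhex-4-en-1-one | CC(C)=CCCC(=O)c1c(O)c(CC=C(C)C)c(OC)c(CC=C(C)C)c1O | intermediate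
6 | diethyl oxalate | CCOC(=O)C(=O)OCC | starting material
7 | ethyl 3-[2,6-dihydroxy-4-methoxy-3,5-bis(3-methylbut-2-enyl)benzoyl]-6-methyl-2-oxohept-5-enoate (open-chain diketo ester) | CCOC(=O)C(=O)C(CC=C(C)C)C(=O)c1c(O)c(CC=C(C)C)c(OC)c(CC=C(C)C)c1O | intermediate (not isolated)
8 | ethyl 5-hydroxy-7-methoxy-3,6,8-tris(3-methylbut-2-enyl)-4-oxochromene-2-carboxylate | CCOC(=O)c1oc2c(CC=C(C)C)c(OC)c(CC=C(C)C)c(O)c2c(=O)c1CC=C(C)C | intermediate
9 | 5-hydroxy-2-(hydroxymethyl)-7-methoxy-3,6,8-tris(3-methylbut-2-enyl)chromen-4-one | OCc1oc2c(CC=C(C)C)c(OC)c(CC=C(C)C)c(O)c2c(=O)c1CC=C(C)C | intermediate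
10 | 5-hydroxy-7-methoxy-3,6,8-tris(3-methylbut-2-enyl)-4-oxochromene-2-carbaldehyde | O=Cc1oc2c(CC=C(C)C)c(OC)c(CC=C(C)C)c(O)c2c(=O)c1CC=C(C)C | intermediate
11 | 2-ethynyl-5-hydroxy-7-methoxy-3,6,8-tris(3-methylbut-2-enyl)chromen-4-one | C#Cc1oc2c(CC=C(C)C)c(OC)c(CC=C(C)C)c(O)c2c(=O)c1CC=C(C)C | intermediate
12 | 2-bromoethanol | OCCBr | starting material
13 | 1-bromo-2-(methoxymethoxy)ethane | COCOCCBr | intermediate
14 | methoxymethyl vinyl ether [(methoxymethoxy)ethene] | COCOC=C | intermediate
15 | chromium hexacarbonyl, Cr(CO)6 | O=C=[Cr](=C=O)(=C=O)(=C=O)(=C=O)=C=O | starting material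
16 | 1-(methoxymethoxy)vinyllithium | [Li]C(=C)OCOC | intermediate (not isolated)
17 | lithium pentacarbonyl[2-(methoxymethoxy)-1-oxidoprop-2-enylidene]chromate (acylchromate) | [Li+].[O-]C(C(=C)OCOC)=[Cr](=C=O)(=C=O)(=C=O)(=C=O)=C=O | intermediate (not isolated)
18 | pentacarbonyl[methoxy(1-(methoxymethoxy)vinyl)carbene]chromium, (CO)5Cr=C(OMe)C(OCH2OMe)=CH2 | COC(C(=C)OCOC)=[Cr](=C=O)(=C=O)(=C=O)(=C=O)=C=O | intermediate
19 | tricarbonylchromium complex of 20, Cr(CO)3 bound η6 to ring B (the π bond is not drawn in the SMILES) | COc1c(CC=C(C)C)c(O)c2c(=O)c(CC=C(C)C)c(-c3cc(OC)c(OCOC)cc3O)oc2c1CC=C(C)C.O=C=[Cr](=C=O)=C=O | intermediate (not isolated)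
20 | 5-hydroxy-2-[2-hydroxy-5-methoxy-4-(methoxymethoxy)phenyl]-7-methoxy-3,6,8-tris(3-methylbut-2-enyl)chromen-4-one | COc1c(CC=C(C)C)c(O)c2c(=O)c(CC=C(C)C)c(-c3cc(OC)c(OCOC)cc3O)oc2c1CC=C(C)C | intermediate
21 | 2-[5-hydroxy-7-methoxy-3,6,8-tris(3-methylbut-2-enyl)-4-oxochromen-2-yl]-5-(methoxymethoxy)cyclohexa-2,5-diene-1,4-dione | COCOC1=CC(=O)C(=CC1=O)c1oc2c(CC=C(C)C)c(OC)c(CC=C(C)C)c(O)c2c(=O)c1CC=C(C)C | intermediate
22 | 2-[2,5-dihydroxy-4-(methoxymethoxy)phenyl]-5-hydroxy-7-methoxy-3,6,8-tris(3-methylbut-2-enyl)chromen-4-one | COc1c(CC=C(C)C)c(O)c2c(=O)c(CC=C(C)C)c(-c3cc(O)c(OCOC)cc3O)oc2c1CC=C(C)C | intermediate (not isolated)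
23 | 5-hydroxy-7-methoxy-3,6,8-tris(3-methylbut-2-enyl)-2-(2,4,5-trihydroxyphenyl)chromen-4-one | COc1c(CC=C(C)C)c(O)c2c(=O)c(CC=C(C)C)c(-c3cc(O)c(O)cc3O)oc2c1CC=C(C)C | target

## Step count and risks

Total: 13 steps. Longest linear sequence: 10 steps (steps 1–7, then 11–13); the carbene branch (steps 8–10) joins at step 11.

**Step 11 (key step).**
- What may go wrong: slow or misdirected insertion, because the alkyne is conjugated to the electron-poor pyranone; capture of the chromium vinylcarbene by the neighbouring C3 prenyl double bond (a 1,6-enyne relationship) before CO insertion; thermal decay of the α-oxygenated carbene complex before it reacts.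
- Fallback (from 5, back at 23): ring B is brought in ready-made. The trianion of 5 (LiN(iPr)2, THF, −78 °C) is added to 2,4,5-tris(methoxymethoxy)benzaldehyde F1, made from commercial 2,4,5-trihydroxybenzaldehyde with chloromethyl methyl ether and iPr2NEt. This gives the aldol adduct F2 as a diastereomer mixture; both new stereocentres are erased in the next operation. Dess–Martin periodinane oxidises F2 to the 1,3-diketone F3 (identical with A2). Cyclodehydration with pyridinium p-toluenesulfonate in toluene at 80 °C closes ring C through one of the two equivalent ring A phenols and gives the tris(methoxymethyl) ether F4 (identical with A5). HCl in methanol at 40 °C then gives 23.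

**Step 3.**
- What may go wrong: O-alkylation of a phenoxide, a second C-alkylation, or incomplete enolisation of the electron-rich bis-phenoxide.
- Fallback (from 4, back at 5): both phenols are protected with chloromethyl methyl ether and NaH in DMF to give 1-[4-methoxy-2,6-bis(methoxymethoxy)-3,5-bis(3-methylbut-2-enyl)phenyl]ethanone F5. Its lithium enolate (LiN(iPr)2, THF, −78 °C) is alkylated with 2 to give the α-prenylated bis-acetal F6, and HCl in methanol at 40 °C returns 5.

**Step 4.**
- What may go wrong: sluggish condensation at the hindered, α-branched polyanion, and acid-induced cyclisation or HX addition at the prenyl groups during the dehydration.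
- Fallback (from 5, back at 8): acid is avoided altogether. Ethyl chlorooxoacetate (3 equiv) in pyridine at 0 °C → rt acylates the phenols, and the ethoxalyl ester next to the ketone undergoes intramolecular C-acylation and dehydration under the same conditions (the ethoxalyl chloride–pyridine chromone synthesis known for 2-hydroxyaryl benzyl ketones). This gives the 5-O-ethoxalyl chromone ester F7. Brief treatment with aqueous NaHCO3 in ethanol cleaves the labile aryl oxalate and gives 8.

**Step 7.**
- What may go wrong: conjugate addition of methanol to the new ethynyl group, which is a vinylogous ynone, or methoxide attack at C2 of the pyranone during the homologation.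
- Fallback (from 10, back at 11): the methanolic carbonate medium is abandoned for an aprotic carbenoid homologation. Lithium (trimethylsilyl)diazomethanide, from Me3SiCHN2 and LiN(iPr)2 in THF at −78 °C, converts the aldehyde, after prior deprotonation of the 5-OH, by Colvin rearrangement directly to 11. No new isolated compound arises.

**Step 13.**
- What may go wrong: acid-promoted ring closure of a prenyl group onto a neighbouring phenol, and autoxidation of the hydroxyquinol during the deprotection.
- Fallback (from 21, back at 23): the acetal is removed at the quinone stage, where it is a vinylogous ester. Dilute aqueous LiOH in THF at 0 °C hydrolyses it by addition–elimination to 2-hydroxy-5-[5-hydroxy-7-methoxy-3,6,8-tris(3-methylbut-2-enyl)-4-oxochromen-2-yl]cyclohexa-2,5-diene-1,4-dione F8. Na2S2O4 in THF/H2O under argon then reduces F8 to 23 without any acid step.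

## Further compounds

F1 | step 11 | 2,4,5-tris(methoxymethoxy)benzaldehyde | COCOc1cc(OCOC)c(OCOC)cc1C=O
F2 | step 11 | 1-[2,6-dihydroxy-4-methoxy-3,5-bis(3-methylbut-2-enyl)phenyl]-2-{hydroxy[2,4,5-tris(methoxymethoxy)phenyl]methyl}-5-methylhex-4-en-1-one (diastereomer mixture) | COCOc1cc(OCOC)c(OCOC)cc1C(O)C(CC=C(C)C)C(=O)c1c(O)c(CC=C(C)C)c(OC)c(CC=C(C)C)c1O
F3 | step 11 | 1-[2,6-dihydroxy-4-methoxy-3,5-bis(3-methylbut-2-enyl)phenyl]-2-(3-methylbut-2-enyl)-3-[2,4,5-tris(methoxymethoxy)phenyl]propane-1,3-dione | COc1c(CC=C(C)C)c(O)c(C(=O)C(CC=C(C)C)C(=O)c2cc(OCOC)c(OCOC)cc2OCOC)c(O)c1CC=C(C)C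
F4 | step 11 | 5-hydroxy-7-methoxy-3,6,8-tris(3-methylbut-2-enyl)-2-[2,4,5-tris(methoxymethoxy)phenyl]chromen-4-one | COc1c(CC=C(C)C)c(O)c2c(=O)c(CC=C(C)C)c(-c3cc(OCOC)c(OCOC)cc3OCOC)oc2c1CC=C(C)C
F5 | step 3 | 1-[4-methoxy-2,6-bis(methoxymethoxy)-3,5-bis(3-methylbut-2-enyl)phenyl]ethanone | CC(=O)c1c(OCOC)c(CC=C(C)C)c(OC)c(CC=C(C)C)c1OCOC
F6 | step 3 | 1-[4-methoxy-2,6-bis(methoxymethoxy)-3,5-bis(3-methylbut-2-enyl)phenyl]-5-methylhex-4-en-1-one | CC(C)=CCCC(=O)c1c(OCOC)c(CC=C(C)C)c(OC)c(CC=C(C)C)c1OCOC
F7 | step 4 | ethyl 5-(2-ethoxy-2-oxoacetyl)oxy-7-methoxy-3,6,8-tris(3-methylbut-2-enyl)-4-oxochromene-2-carboxylate | CCOC(=O)c1oc2c(CC=C(C)C)c(OC)c(CC=C(C)C)c(OC(=O)C(=O)OCC)c2c(=O)c1CC=C(C)C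
F0 | step 7 | none | none
F8 | step 13 | 2-hydroxy-5-[5-hydroxy-7-methoxy-3,6,8-tris(3-methylbut-2-enyl)-4-oxochromen-2-yl]cyclohexa-2,5-diene-1,4-dione | OC1=CC(=O)C(=CC1=O)c1oc2c(CC=C(C)C)c(OC)c(CC=C(C)C)c(O)c2c(=O)c1CC=C(C)C
A1 | alternative 1 | 4-methoxy-3,5-bis(3-methylbut-2-enyl)-6-{3-(3-methylbut-2-enyl)-2,4-dioxo-4-[2,4,5-tris(methoxymethoxy)phenyl]butyl}pyran-2-one | COc1c(CC=C(C)C)c(=O)oc(CC(=O)C(CC=C(C)C)C(=O)c2cc(OCOC)c(OCOC)cc2OCOC)c1CC=C(C)C
A2 | alternative 1 | 1-[2,6-dihydroxy-4-methoxy-3,5-bis(3-methylbut-2-enyl)phenyl]-2-(3-methylbut-2-enyl)-3-[2,4,5-tris(methoxymethoxy)phenyl]propane-1,3-dione | COc1c(CC=C(C)C)c(O)c(C(=O)C(CC=C(C)C)C(=O)c2cc(OCOC)c(OCOC)cc2OCOC)c(O)c1CC=C(C)C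
A3 | alternative 2 | 2,6-dihydroxy-4-methoxy-3,5-bis(3-methylbut-2-enyl)benzaldehyde | COc1c(CC=C(C)C)c(O)c(C=O)c(O)c1CC=C(C)C
A4 | alternative 2 | 1,2,4-tris(methoxymethoxy)-5-(5-methylhex-4-en-1-ynyl)benzene | COCOc1cc(OCOC)c(OCOC)cc1C#CCC=C(C)C
A5 | alternative 2 | 5-hydroxy-7-methoxy-3,6,8-tris(3-methylbut-2-enyl)-2-[2,4,5-tris(methoxymethoxy)phenyl]chromen-4-one | COc1c(CC=C(C)C)c(O)c2c(=O)c(CC=C(C)C)c(-c3cc(OCOC)c(OCOC)cc3OCOC)oc2c1CC=C(C)C
A6 | alternative 3 | 1-[2,6-difluoro-4-methoxy-3,5-bis(3-methylbut-2-enyl)phenyl]-2-(3-methylbut-2-enyl)-3-[2,4,5-tris(methoxymethoxy)phenyl]propane-1,3-dione | COc1c(CC=C(C)C)c(F)c(C(=O)C(CC=C(C)C)C(=O)c2cc(OCOC)c(OCOC)cc2OCOC)c(F)c1CC=C(C)C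
A7 | alternative 3 | 5-fluoro-7-methoxy-3,6,8-tris(3-methylbut-2-enyl)-2-[2,4,5-tris(methoxymethoxy)phenyl]chromen-4-one | COc1c(CC=C(C)C)c(F)c2c(=O)c(CC=C(C)C)c(-c3cc(OCOC)c(OCOC)cc3OCOC)oc2c1CC=C(C)C
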